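## Retrosynthetic overview (carotenoid numbering)

1. The last C=C, C11'=C12', comes from a Wittig reaction of an ε-end C15 phosphonium salt with an acetylenic C25 aldehyde. The acetylenic half always reacts as the electrophile, so the 9E enyne never passes through an allylic ylide. The silyl ether is removed last.
2. The key bond is C15–C15', at the centre of the chromophore. It is made by an intermolecular vinylogous Mukaiyama aldol reaction of the acetylenic C20 dimethyl acetal with the C5 silyl dienol ether of tiglaldehyde, followed by E1cB loss of methanol.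
3. The C20 acetal comes from a C15 enynal and a C5 phosphonate (HWE). The C15 enynal comes from Sonogashira coupling of a ring enol triflate with (E)-3-methylpent-2-en-4-yn-1-ol.
4. C3 is derived from ketoisophorone by ene-reductase reduction and then substrate-controlled hydrogenation. C6' is derived from racemic α-ionone by ester crystallisation and lipase resolution.
5. No ring is formed. Both six-membered rings are bought (ketoisophorone, α-ionone). The hydroxy ring is elaborated first and the ε ring is attached last.

Assumption: the α-ionol 4-nitrobenzoate that crystallises from hexane is the (6R*,9S*) racemate.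

Handling: all polyene steps are run under argon in dim light, and chromatography uses silica pre-washed with 1% Et3N.

## Route

Step 1
Reactants: 1 ketoisophorone (2,6,6-trimethylcyclohex-2-ene-1,4-dione)
Product: 2 (6R)-2,2,6-trimethylcyclohexane-1,4-dione (levodione)
Conditions: ene-reductase OYE2, NADP+ (cat.), glucose dehydrogenase, D-glucose (1.5 equiv), phosphate buffer pH 7, 30 °C; recrystallise from iPr2O/hexane
Reagents that add atoms: none
Why: In this old-yellow-enzyme asymmetric conjugate reduction, flavin hydride and an active-site proton add anti across the activated C=C inside the chiral pocket, which sets 6R in high ee that crystallisation raises further.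

Step 2
Reactants: 2 levodione
Product: 3 (4R,6R)-4-hydroxy-2,2,6-trimethylcyclohexanone (actinol)
Conditions: H2 (5 bar), Raney Ni, MeOH, rt; crystallise from iPr2O/hexane
Reagents that add atoms: none
Why: In this chemoselective, substrate-controlled heterogeneous hydrogenation the C1 carbonyl is shielded by the quaternary carbon and hydrogen reaches C4 from the side away from the axial C2 methyl group, giving the axial 4R alcohol trans to the 6-methyl group (about 4:1), with the cis isomer removed by crystallisation.

Step 3
Reactants: 3 actinol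
Product: 4 (4R,6R)-4-(tert-butyldimethylsilyloxy)-2,2,6-trimethylcyclohexanone
Conditions: TBSCl, imidazole, DMF, rt
Reagents that add atoms: tert-butyldimethylsilyl chloride, CC(C)(C)[Si](C)(C)Cl
Why: Standard imidazole-promoted silylation of the secondary alcohol does not touch the C–O stereocentre and gives an ether that tolerates base, hydride, palladium and mild Lewis acid.

Step 4
Reactants: 4 silyloxy ketone
Product: 6 (4R)-4-(tert-butyldimethylsilyloxy)-2,6,6-trimethylcyclohex-1-en-1-yl trifluoromethanesulfonate, via lithium enolate 5 (not isolated)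
Conditions: LiN(iPr)2 (commercial solution, 1.2 equiv), THF, −78 → 0 °C; PhNTf2 (1.2 equiv), 0 °C → rt
Reagents that add atoms: N-phenylbis(trifluoromethanesulfonimide), O=S(=O)(N(c1ccccc1)S(=O)(=O)C(F)(F)F)C(F)(F)F
Why: In this enol triflate formation only C6 carries an α-hydrogen, so a single enolate forms and is O-sulfonylated, which deliberately erases the auxiliary C6 centre and leaves the remote 4R centre untouched.

Step 5
Reactants: 6 enol triflate; 7 (2E)-3-methylpent-2-en-4-yn-1-ol
Product: 8 (2E)-5-[(4R)-4-(tert-butyldimethylsilyloxy)-2,6,6-trimethylcyclohex-1-en-1-yl]-3-methylpent-2-en-4-yn-1-ol (C15 enynol)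
Conditions: Pd(PPh3)4 (5 mol %), CuI (10 mol %), Et3N (3 equiv), DMF, 50 °C, Ar
Reagents that add atoms: none
Why: Sonogashira coupling of the vinyl triflate with the terminal alkyne forms C6–C7 without involving the trisubstituted alkene of 7, so the 9E geometry is carried over unchanged.

Step 6
Reactants: 8 C15 enynol
Product: 9 (2E)-5-[(4R)-4-(tert-butyldimethylsilyloxy)-2,6,6-trimethylcyclohex-1-en-1-yl]-3-methylpent-2-en-4-ynal (C15 enynal)
Conditions: MnO2 (20 equiv), CH2Cl2, rt, dark
Reagents that add atoms: none
Why: Selective MnO2 oxidation of the primary allylic alcohol is neutral and leaves the alkene geometry, the alkyne and the silyl ether intact.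

Step 7
Reactants: 9 C15 enynal; 10 ethyl (2E)-4-(diethoxyphosphoryl)-3-methylbut-2-enoate (commercial, contains some Z isomer)
Product: 12 ethyl (2E,4E,6E)-9-[(4R)-4-(tert-butyldimethylsilyloxy)-2,6,6-trimethylcyclohex-1-en-1-yl]-3,7-dimethylnona-2,4,6-trien-8-ynoate (C20 ester), via lithiated phosphonate 11 (not isolated)
Conditions: 10 (1.5 equiv), n-BuLi (1.45 equiv), THF/DMPU 4:1, −78 °C; then 9, −78 → 0 °C; chromatography
Reagents that add atoms: none
Why: This Horner-Wadsworth-Emmons olefination with the stabilised allylic phosphonate anion, standard in retinoid work, gives the 11E alkene and mainly the 13E ester, and the minor 13Z isomer is removed on silica.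

Step 8
Reactants: 12 C20 ester
Product: 13 (2E,4E,6E)-9-[(4R)-4-(tert-butyldimethylsilyloxy)-2,6,6-trimethylcyclohex-1-en-1-yl]-3,7-dimethylnona-2,4,6-trien-8-yn-1-ol (C20 alcohol)
Conditions: iBu2AlH (2.5 equiv), CH2Cl2, −78 °C; aq. potassium sodium tartrate work-up
Reagents that add atoms: none
Why: 1,2-Reduction of the conjugated ester by iBu2AlH at low temperature stops cleanly at the allylic alcohol and does not affect the enyne or the silyl ether.

Step 9
Reactants: 13 C20 alcohol
Product: 14 (2E,4E,6E)-9-[(4R)-4-(tert-butyldimethylsilyloxy)-2,6,6-trimethylcyclohex-1-en-1-yl]-3,7-dimethylnona-2,4,6-trien-8-ynal (C20 aldehyde)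
Conditions: MnO2 (20 equiv), CH2Cl2, rt, dark
Reagents that add atoms: none
Why: MnO2 allylic oxidation is the mildest way to a retinal-type polyenal and keeps the all-E geometry.

Step 10
Reactants: 14 C20 aldehyde
Product: 15 (2E,4E,6E)-1,1-dimethoxy-3,7-dimethyl-9-[(4R)-4-(tert-butyldimethylsilyloxy)-2,6,6-trimethylcyclohex-1-en-1-yl]nona-2,4,6-trien-8-yne (C20 dimethyl acetal)
Conditions: HC(OMe)3 (3 equiv), PPTS (5 mol %), MeOH, 0 °C → rt; quench with Et3N; used after filtration through basic alumina
Reagents that add atoms: trimethyl orthoformate, COC(OC)OC; methanol, CO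
Why: Acid-catalysed acetalisation is driven by the orthoester as water scavenger, and the weak acid at or below rt leaves the secondary silyl ether and the polyene geometry intact.

Step 11
Reactants: 16 tiglaldehyde ((2E)-2-methylbut-2-enal)
Product: 17 (1E)-2-methyl-1-(trimethylsilyloxy)buta-1,3-diene (C5 silyl dienol ether)
Conditions: TMSOTf (1.1 equiv), Et3N (1.5 equiv), Et2O, 0 °C → rt; distil
Reagents that add atoms: trimethylsilyl trifluoromethanesulfonate, C[Si](C)(C)OS(=O)(=O)C(F)(F)F
Why: In this soft enolisation, O-silylation activates the enal and Et3N removes a γ-proton to give the conjugated silyl dienol ether, whose enol geometry is irrelevant because it is lost in the next step.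

Step 12 (key step)
Reactants: 15 C20 dimethyl acetal; 17 C5 silyl dienol ether
Product: 18 (2E,6E,8E,10E)-5-methoxy-2,7,11-trimethyl-13-[(4R)-4-(tert-butyldimethylsilyloxy)-2,6,6-trimethylcyclohex-1-en-1-yl]trideca-2,6,8,10-tetraen-12-ynal (both C5 epimers)
Conditions: 17 (1.5 equiv), ZnCl2 (10 mol %, solution in EtOAc), CH2Cl2, −20 → 0 °C; quench with Et3N then aq. NaHCO3
Reagents that add atoms: none
Why: In this intermolecular vinylogous Mukaiyama aldol reaction the Lewis acid ionises the acetal and the dienol ether attacks through its unhindered γ-terminus (α-attack would build a quaternary carbon), forming C15–C15' and releasing the E α-methyl enal, which is far less reactive than the acetal so no second addition occurs, and the new methoxy-bearing centre is removed in step 13.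

Step 13
Reactants: 18 δ-methoxy enal
Product: 19 (2E,4E,6E,8E,10E)-2,7,11-trimethyl-13-[(4R)-4-(tert-butyldimethylsilyloxy)-2,6,6-trimethylcyclohex-1-en-1-yl]trideca-2,4,6,8,10-pentaen-12-ynal (C25 aldehyde)
Conditions: DBU (1.5 equiv), 4 Å molecular sieves, toluene, rt → 40 °C
Reagents that add atoms: none
Why: In this vinylogous E1cB elimination, γ-deprotonation of the enal expels the δ-methoxide to give the fully conjugated polyenal with the thermodynamically favoured E central double bond.

Step 14
Reactants: 20 racemic α-ionone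
Product: 21 α-ionol ((3E)-4-(2,6,6-trimethylcyclohex-2-en-1-yl)but-3-en-2-ol) as all four stereoisomers
Conditions: NaBH4, CeCl3·7H2O, MeOH, 0 °C
Reagents that add atoms: none
Why: Luche reduction gives clean 1,2-reduction of the enone and installs a carbinol handle (about 1:1 at C9) for the resolution.

Step 15
Reactants: 21 α-ionol mixture
Product: 22 racemic (6R*,9S*)-α-ionyl 4-nitrobenzoate (single diastereomer)
Conditions: 4-nitrobenzoyl chloride, pyridine, DMAP (cat.), CH2Cl2, 0 °C → rt; repeated crystallisation from hexane
Reagents that add atoms: 4-nitrobenzoyl chloride, O=C(Cl)c1ccc(cc1)[N+](=O)[O-]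
Why: Acylation turns the oily diastereomeric alcohols into crystalline esters of different solubility, so fractional crystallisation delivers one racemic diastereomer in which the C6 and C9 configurations are tied to each other.

Step 16
Reactants: 22 racemic (6R*,9S*) ester
Product: 23 racemic (6R*,9S*)-α-ionol
Conditions: K2CO3 (0.2 equiv), MeOH, rt
Reagents that add atoms: none
Why: Base-catalysed transesterification of the activated aryl ester cleaves the acyl–oxygen bond only, so neither stereocentre is touched.

Step 17
Reactants: 23 racemic (6R*,9S*)-α-ionol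
Product: 24 (2S,3E)-4-[(1R)-2,6,6-trimethylcyclohex-2-en-1-yl]but-3-en-2-ol ((6R,9S)-α-ionol)
Conditions: lipase PS (Burkholderia cepacia), vinyl acetate, t-BuOMe, rt, to about 55% conversion; chromatography
Reagents that add atoms: none
Why: In this lipase kinetic resolution the enzyme follows the Kazlauskas rule and acetylates the 9R carbinol, so the (6S,9R) enantiomer is removed as its acetate and the unreacted 9S alcohol, which carries the 6R ring because 23 is one diastereomer, is recovered in high ee.

Step 18
Reactants: 24 (6R,9S)-α-ionol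
Product: 25 (R)-α-ionone
Conditions: MnO2 (15 equiv), CH2Cl2, rt
Reagents that add atoms: none
Why: Neutral MnO2 allylic oxidation removes the auxiliary C9 centre without enolising the γ-position, so the 6R centre keeps its configuration.

Step 19
Reactants: 25 (R)-α-ionone; 26 vinylmagnesium bromide
Product: 27 (1E)-3-methyl-1-[(1R)-2,6,6-trimethylcyclohex-2-en-1-yl]penta-1,4-dien-3-ol (both C3 epimers)
Conditions: CH2=CHMgBr (1.3 equiv), THF, −30 → 0 °C; aqueous quench
Reagents that add atoms: none
Why: Grignard 1,2-addition to the enone outruns γ-deprotonation at low temperature, so C6' is preserved, and the new carbinol centre is irrelevant because it is ionised in step 20.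

Step 20
Reactants: 27 vinyl carbinol
Product: 28 [(2E,4E)-3-methyl-5-[(1R)-2,6,6-trimethylcyclohex-2-en-1-yl]penta-2,4-dien-1-yl]triphenylphosphonium bromide (C15 salt)
Conditions: PPh3·HBr (1.05 equiv), MeOH, 0 °C → rt; crystallise from EtOAc/acetone
Reagents that add atoms: triphenylphosphine hydrobromide, [Br-].c1ccc(cc1)[PH+](c1ccccc1)c1ccccc1
Why: In this SN1' phosphonium salt formation the tertiary bis-allylic alcohol ionises under mild acid, PPh3 captures the cation at its unhindered primary end with allylic transposition, crystallisation enriches the 9'E salt, and the C6'–H bond is not involved.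

Step 21
Reactants: 28 C15 salt; 19 C25 aldehyde
Product: 30 (3R,6'R)-3-(tert-butyldimethylsilyloxy)-7,8-didehydro-β,ε-carotene, via phosphorus ylide 29 (not isolated)
Conditions: NaOMe (1.3 equiv), CH2Cl2/MeOH, 0 °C → rt; then reflux in n-heptane, 3 h, Ar, dark; chromatography
Reagents that add atoms: none
Why: Wittig olefination with the semi-stabilised allylic ylide forms C11'=C12', a short thermal equilibration converts the hindered 11'Z isomer to all-E, and methoxide at rt is too weak to deprotonate C6' or disturb C3.

Step 22
Reactants: 30 silyl ether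
Product: 31 (3R,6'R)-7,8-didehydro-β,ε-caroten-3-ol (crocoxanthin, target)
Conditions: Bu4NF (3 equiv), AcOH (3 equiv), THF, rt; crystallise from CH2Cl2/MeOH
Reagents that add atoms: none
Why: Buffered fluoride desilylation cleaves only the Si–O bond, so the 3R configuration and the polyene geometry are retained and crystallisation gives the all-E single enantiomer.

## Compound list

1 | ketoisophorone | CC1=CC(=O)CC(C)(C)C1=O | starting material
2 | (6R)-levodione | C[C@@H]1CC(=O)CC(C)(C)C1=O | intermediate
3 | (4R,6R)-actinol | C[C@@H]1C[C@@H](O)CC(C)(C)C1=O | intermediate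
4 | (4R,6R)-4-(tert-butyldimethylsilyloxy)-2,2,6-trimethylcyclohexanone | C[C@@H]1C[C@@H](O[Si](C)(C)C(C)(C)C)CC(C)(C)C1=O | intermediate
5 | lithium enolate of 4 | [Li+].[O-]C1=C(C)C[C@@H](O[Si](C)(C)C(C)(C)C)CC1(C)C | intermediate
6 | (4R)-enol triflate | FC(F)(F)S(=O)(=O)OC1=C(C)C[C@@H](O[Si](C)(C)C(C)(C)C)CC1(C)C | intermediate
7 | (2E)-3-methylpent-2-en-4-yn-1-ol | C#C/C(C)=C/CO | starting material
8 | C15 enynol | OC/C=C(\C)C#CC1=C(C)C[C@@H](O[Si](C)(C)C(C)(C)C)CC1(C)C | intermediate
9 | C15 enynal | O=C/C=C(\C)C#CC1=C(C)C[C@@H](O[Si](C)(C)C(C)(C)C)CC1(C)C | intermediate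
10 | ethyl (2E)-4-(diethoxyphosphoryl)-3-methylbut-2-enoate | CCOC(=O)/C=C(\C)CP(=O)(OCC)OCC | starting material
11 | lithiated phosphonate from 10 | [Li+].CCOC(=O)/C=C(\C)[CH-]P(=O)(OCC)OCC | intermediate
12 | C20 ester | CCOC(=O)/C=C(C)/C=C/C=C(\C)C#CC1=C(C)C[C@@H](O[Si](C)(C)C(C)(C)C)CC1(C)C | intermediate
13 | C20 alcohol | OC/C=C(C)/C=C/C=C(\C)C#CC1=C(C)C[C@@H](O[Si](C)(C)C(C)(C)C)CC1(C)C | intermediate
14 | C20 aldehyde | O=C/C=C(C)/C=C/C=C(\C)C#CC1=C(C)C[C@@H](O[Si](C)(C)C(C)(C)C)CC1(C)C | intermediate
15 | C20 dimethyl acetal | COC(OC)/C=C(C)/C=C/C=C(\C)C#CC1=C(C)C[C@@H](O[Si](C)(C)C(C)(C)C)CC1(C)C | intermediate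
16 | tiglaldehyde | C/C=C(\C)C=O | starting material
17 | (1E)-2-methyl-1-(trimethylsilyloxy)buta-1,3-diene | C=C/C(C)=C/O[Si](C)(C)C | intermediate
18 | δ-methoxy C25 enal (epimers at the methoxy carbon) | O=C/C(C)=C/CC(OC)/C=C(C)/C=C/C=C(\C)C#CC1=C(C)C[C@@H](O[Si](C)(C)C(C)(C)C)CC1(C)C | intermediate
19 | C25 aldehyde | O=C/C(C)=C/C=C/C=C(C)/C=C/C=C(\C)C#CC1=C(C)C[C@@H](O[Si](C)(C)C(C)(C)C)CC1(C)C | intermediate
20 | racemic α-ionone | CC1=CCCC(C)(C)C1/C=C/C(C)=O | starting material
21 | α-ionol, four stereoisomers | CC1=CCCC(C)(C)C1/C=C/C(C)O | intermediate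
22 | racemic (6R*,9S*)-α-ionyl 4-nitrobenzoate | CC1=CCCC(C)(C)[C@H]1/C=C/[C@H](C)OC(=O)c1ccc(cc1)[N+](=O)[O-].CC1=CCCC(C)(C)[C@@H]1/C=C/[C@@H](C)OC(=O)c1ccc(cc1)[N+](=O)[O-] | intermediate
23 | racemic (6R*,9S*)-α-ionol | CC1=CCCC(C)(C)[C@H]1/C=C/[C@H](C)O.CC1=CCCC(C)(C)[C@@H]1/C=C/[C@@H](C)O | intermediate
24 | (6R,9S)-α-ionol | CC1=CCCC(C)(C)[C@H]1/C=C/[C@H](C)O | intermediate
25 | (R)-α-ionone | CC1=CCCC(C)(C)[C@H]1/C=C/C(C)=O | intermediate
26 | vinylmagnesium bromide | C=C[Mg]Br | starting material
27 | (6'R)-vinyl-α-ionol (epimers at the carbinol carbon) | CC1=CCCC(C)(C)[C@H]1/C=C/C(C)(O)C=C | intermediate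
28 | ε-end C15 triphenylphosphonium bromide | CC1=CCCC(C)(C)[C@H]1/C=C/C(C)=C/C[P+](c1ccccc1)(c1ccccc1)c1ccccc1.[Br-] | intermediate
29 | ylide from 28 | CC1=CCCC(C)(C)[C@H]1/C=C/C(C)=C/C=P(c1ccccc1)(c1ccccc1)c1ccccc1 | intermediate
30 | crocoxanthin tert-butyldimethylsilyl ether | CC1=CCCC(C)(C)[C@H]1/C=C/C(C)=C/C=C/C(C)=C/C=C/C=C(C)/C=C/C=C(\C)C#CC1=C(C)C[C@@H](O[Si](C)(C)C(C)(C)C)CC1(C)C | intermediate
31 | (3R,6'R)-crocoxanthin | CC1=CCCC(C)(C)[C@H]1/C=C/C(C)=C/C=C/C(C)=C/C=C/C=C(C)/C=C/C=C(\C)C#CC1=C(C)C[C@@H](O)CC1(C)C | target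

## Step count and risks

Total steps: 22. The longest linear sequence is 14 steps, from 1 to 31 through steps 1–10, 12, 13, 21 and 22. The ε branch contributes 9 steps (14–22).

**Risk 1, step 12 (together with its feed, step 10).** The polyenyl oxocarbenium ion is strongly stabilised and may react sluggishly. The Lewis acid may also isomerise or degrade the polyene.

The fallback sets out from aldehyde 14 and comes back at 19. It replaces acetal chemistry by a phosphonate olefination. Commercial ethyl tiglate is brominated with NBS to ethyl (2E)-4-bromo-2-methylbut-2-enoate F1. An Arbuzov reaction with P(OEt)3 gives ethyl (2E)-4-(diethoxyphosphoryl)-2-methylbut-2-enoate F2. n-BuLi converts this into the lithiated phosphonate F3, which olefinates 14 to the all-E C25 ethyl ester F4. iBu2AlH then gives the C25 allylic alcohol F5, and MnO2 oxidation returns 19.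

**Risk 2, step 15.** The fractional crystallisation may stall at incomplete diastereomeric purity, which would cap the ee reached in step 17.

The fallback sets out from racemic 20 and comes back at 25, bypassing steps 14–18. It uses physical separation instead of derivatisation. Racemic α-ionone is resolved directly by preparative (simulated moving bed) chromatography on cellulose tris(3,5-dimethylphenylcarbamate) with hexane/iPrOH, and the dextrorotatory R enantiomer is collected. No new compound is made.

**Risk 3, step 5.** Oxidative addition of zerovalent palladium into the tetrasubstituted, neopentyl-flanked triflate may be slow enough for alkyne homocoupling to dominate.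

The fallback sets out from ketone 4 (with 7) and comes back at 8. It forms C6–C7 by carbonyl addition instead of cross-coupling. Two equivalents of n-BuLi convert 7 into the dilithio enynolate F6, which adds to 4 to give the tertiary propargylic diol F7. Ac2O/pyridine acetylates only the primary hydroxyl, giving the monoacetate F8. POCl3/pyridine at 90 °C dehydrates F8 in the only possible direction to the ring enyne acetate F9. K2CO3/MeOH then returns 8.

## Further compounds

F1 | step 12 | ethyl (2E)-4-bromo-2-methylbut-2-enoate | BrC/C=C(\C)C(=O)OCC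
F2 | step 12 | ethyl (2E)-4-(diethoxyphosphoryl)-2-methylbut-2-enoate | CCOC(=O)/C(C)=C/CP(=O)(OCC)OCC
F3 | step 12 | lithiated phosphonate from F2 | [Li+].CCOC(=O)/C(C)=C/[CH-]P(=O)(OCC)OCC
F4 | step 12 | all-E C25 ethyl ester | CCOC(=O)/C(C)=C/C=C/C=C(C)/C=C/C=C(\C)C#CC1=C(C)C[C@@H](O[Si](C)(C)C(C)(C)C)CC1(C)C
F5 | step 12 | all-E C25 allylic alcohol | OC/C(C)=C/C=C/C=C(C)/C=C/C=C(\C)C#CC1=C(C)C[C@@H](O[Si](C)(C)C(C)(C)C)CC1(C)C
F0 | step 15 | none | none
F6 | step 5 | dilithio derivative of 7 | [Li+].[Li+].[C-]#C/C(C)=C/C[O-]
F7 | step 5 | tertiary propargylic diol (carbinol centre unassigned) | C[C@@H]1C[C@@H](O[Si](C)(C)C(C)(C)C)CC(C)(C)C1(O)C#C/C(C)=C/CO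
F8 | step 5 | primary monoacetate of F7 | C[C@@H]1C[C@@H](O[Si](C)(C)C(C)(C)C)CC(C)(C)C1(O)C#C/C(C)=C/COC(C)=O
F9 | step 5 | acetate of 8 | CC(=O)OC/C=C(\C)C#CC1=C(C)C[C@@H](O[Si](C)(C)C(C)(C)C)CC1(C)C
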